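**Plan**
1. Cuts: the phenol O–acetal C bond of the 1,3-dioxin ring (ring C); in ring A the bond between the two ring-fusion carbons and the bond between the methoxy carbon and the formyl-bearing carbon, which also opens pyran ring B; the acetal C–alkyne bond; the bond between the carbinol carbon and the acetyl-bearing carbon; the pyridine ring of the isoquinoline.
2. Enabling feature: ring A is a pentasubstituted benzene with oxygen on two meta carbons, fused to ring B. Its methoxy carbon and the neighbouring fusion carbon (the one on the acetal carbon) map onto a methoxyalkyne; its formyl-bearing carbon, hydroxy carbon, CH and second fusion carbon map onto C3, C4, C5 and C6 of a 3-carbomethoxy-4-alkoxy-2-pyrone.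
3. Forward: pyrone, then γ-pyronyl allylboronate; orsellinaldehyde, then isoquinoline, then its 7-carbaldehyde; allylboration joins the halves; an alkynyl mixed acetal is built on the new hydroxyl; heat closes rings A and B with loss of CO2; redox adjustment; acid closes ring C.
4. Stereochemistry: both carbon stereocentres arise in one closed-chair allylboration (E-boronate gives anti, the chiral phosphoric acid selects the face). The acetyl group travels as a vinyl group, so its α-centre can neither epimerise nor eliminate. The acetal centre is fixed only at the end, where the bridged ring allows one configuration.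
5. The acetal tether stays acyclic until then: a monocyclic 2,4-cis-benzodioxin would need both substituents axial and is not the isomer that acetal formation favours.

Key step: step 14

Remark: the acetal carbon made in step 13 is carried as both epimers, because the last step converts either one into the single bridged acetal.
Remark: the facial preference of the (R)-configured phosphoric acid in step 11 is assumed to follow that known for simple aryl aldehydes; the antipodal acid is used if the sense proves opposite.

**Step 1**
Reactants: 1 dimethyl malonate; 2 diketene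
Product: 5 methyl 4-hydroxy-6-methyl-2-oxo-2H-pyran-3-carboxylate, via sodium dimethyl malonate 3 (not isolated), via sodium acylmalonate enolate 4 (not isolated)
Conditions: NaH, THF, 0 °C; 2, 0 → 60 °C; aqueous HCl
Reagents that add atoms: none
Why: C-acylation of the malonate anion by diketene followed by lactonisation of the enolised triketo ester onto one ester group is the established cyclocondensation route to 3-carbalkoxy-4-hydroxy-6-methyl-2-pyrones.

**Step 2**
Reactants: 5 methyl 4-hydroxy-6-methyl-2-oxo-2H-pyran-3-carboxylate
Product: 6 methyl 4-(methoxymethoxy)-6-methyl-2-oxo-2H-pyran-3-carboxylate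
Conditions: MeOCH2Cl, i-Pr2NEt, CH2Cl2, 0 °C
Reagents that add atoms: chloromethyl methyl ether COCCl
Why: the acidic 4-hydroxyl is O-alkylated by the hard electrophile (Williamson-type ether formation), which masks the future ring A phenol in a form that the last step removes.

**Step 3**
Reactants: 6 methyl 4-(methoxymethoxy)-6-methyl-2-oxo-2H-pyran-3-carboxylate
Product: 10 methyl 4-(methoxymethoxy)-2-oxo-6-[(E)-prop-1-enyl]-2H-pyran-3-carboxylate, via lithium dienolate 7 (not isolated), via lithium aldolate 8 (not isolated), via aldol mesylate 9 (not isolated)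
Conditions: LiN(SiMe3)2, THF, −78 °C; CH3CHO; MeSO2Cl, −78 → 0 °C; DBU, 0 °C → rt
Reagents that add atoms: acetaldehyde CC=O
Why: the 6-methyl group of a 2-pyrone is deprotonated as a vinylogous enolate that adds to aldehydes (vinylogous aldol addition), and mesylation followed by E1cB elimination into conjugation should give the E-alkene, a stable handle for metathesis.

**Step 4**
Reactants: 10 methyl 4-(methoxymethoxy)-2-oxo-6-[(E)-prop-1-enyl]-2H-pyran-3-carboxylate
Product: 11 methyl 4-(methoxymethoxy)-2-oxo-6-[(E)-3-(4,4,5,5-tetramethyl-1,3,2-dioxaborolan-2-yl)prop-1-enyl]-2H-pyran-3-carboxylate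
Conditions: allylboronic acid pinacol ester (3 equiv), second-generation Grubbs catalyst RuCl2(=CHPh)(H2IMes)(PCy3) (5 mol%), CH2Cl2, 40 °C
Reagents that add atoms: allylboronic acid pinacol ester C=CCB1OC(C)(C)C(C)(C)O1
Why: olefin cross-metathesis of the conjugated propenyl group with the allylboronate releases propene and is expected to give the thermodynamically favoured E-configured γ-substituted allylboronate.

**Step 5**
Reactants: 12 2,4-dihydroxy-6-methylbenzaldehyde
Product: 13 2-hydroxy-4-(methoxymethoxy)-6-methylbenzaldehyde
Conditions: MeOCH2Cl (1.05 equiv), i-Pr2NEt, CH2Cl2, 0 °C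
Reagents that add atoms: chloromethyl methyl ether COCCl
Why: the 4-hydroxyl is the more acidic one and is not hydrogen-bonded to the aldehyde, so mono-alkylation (Williamson-type ether formation) should occur there.

**Step 6**
Reactants: 13 2-hydroxy-4-(methoxymethoxy)-6-methylbenzaldehyde
Product: 14 2-methoxy-4-(methoxymethoxy)-6-methylbenzaldehyde
Conditions: MeI, K2CO3, DMF, 40 °C
Reagents that add atoms: iodomethane CI
Why: Williamson methylation of the remaining chelated phenol installs the methoxy group that ends up at C8 of the isoquinoline.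

**Step 7**
Reactants: 14 2-methoxy-4-(methoxymethoxy)-6-methylbenzaldehyde
Product: 17 3-iodo-2-methoxy-4-(methoxymethoxy)-6-methylbenzaldehyde, via lithium α-amino alkoxide 15 (not isolated), via aryllithium 16 (not isolated)
Conditions: 1-methylpiperazine, n-BuLi, THF, −20 °C; 14; n-BuLi, −20 °C; I2, −78 °C → rt; aqueous NH4Cl, Na2S2O3
Reagents that add atoms: iodine II
Why: temporary conversion of the aldehyde into a lithium α-amino alkoxide allows directed ortho-metalation at the only position flanked by the methoxy and methoxymethoxy groups, and the iodine quench leaves a handle for later formylation.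

**Step 8**
Reactants: 17 3-iodo-2-methoxy-4-(methoxymethoxy)-6-methylbenzaldehyde
Product: 18 N-tert-butyl aldimine of 17
Conditions: t-BuNH2, 4 Å molecular sieves, CH2Cl2, rt
Reagents that add atoms: tert-butylamine CC(C)(C)N
Why: condensation with a hindered primary amine (imine formation) protects the aldehyde against addition and activates the ortho-methyl group for lateral lithiation.

**Step 9**
Reactants: 18 N-tert-butyl aldimine of 17
Product: 21 7-iodo-8-methoxy-6-(methoxymethoxy)-3-methylisoquinoline, via benzylic lithium imine 19 (not isolated), via keto imine 20 (not isolated)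
Conditions: LiN(i-Pr)2, THF, −78 °C; MeC(O)N(OMe)Me, −78 → −40 °C; NH4OAc, MeOH, 50 °C
Reagents that add atoms: N-methoxy-N-methylacetamide CC(=O)N(C)OC; ammonium acetate [NH4+].CC([O-])=O
Why: lateral lithiation of the ortho-methyl aldimine, acylation by the N-methoxy-N-methylamide and ammonia-induced cyclocondensation of the resulting 2-acetonyl aldimine is a known isoquinoline annulation, and it builds the pyridine ring with its 3-methyl group.

**Step 10**
Reactants: 21 7-iodo-8-methoxy-6-(methoxymethoxy)-3-methylisoquinoline
Product: 23 8-methoxy-6-(methoxymethoxy)-3-methylisoquinoline-7-carbaldehyde, via arylmagnesium chloride 22 (not isolated)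
Conditions: i-PrMgCl·LiCl, THF, −20 °C; DMF, −20 → 0 °C; aqueous NH4Cl
Reagents that add atoms: N,N-dimethylformamide CN(C)C=O
Why: iodine–magnesium exchange is faster than addition of the Grignard reagent to the isoquinoline, and formylation of the arylmagnesium places the aldehyde between the two oxygen substituents, a position that electrophilic substitution would not select.

**Step 11**
Reactants: 23 8-methoxy-6-(methoxymethoxy)-3-methylisoquinoline-7-carbaldehyde; 11 γ-pyronyl allylboronate
Product: 25 methyl 6-[(1R,2R)-1-hydroxy-1-[8-methoxy-6-(methoxymethoxy)-3-methylisoquinolin-7-yl]but-3-en-2-yl]-4-(methoxymethoxy)-2-oxo-2H-pyran-3-carboxylate, via isoquinolinium tetrafluoroborate 24 (not isolated)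
Conditions: HBF4·OEt2 (0.95 equiv), CH2Cl2, 0 °C; 11 (1.3 equiv), (R)-3,3'-bis(2,4,6-triisopropylphenyl)-1,1'-binaphthyl-2,2'-diyl hydrogen phosphate ((R)-TRIP, 10 mol%), 4 Å molecular sieves, CH2Cl2–toluene, −30 → 0 °C; aqueous NaHCO3
Reagents that add atoms: none
Why: Brønsted acid-catalysed allylboration runs through a closed chair transition state in which the E-configured γ-pyronyl boronate gives the anti relation of hydroxyl and pyronyl groups, while the chiral phosphoric acid is expected to direct addition to the Re face of the aldehyde (R at the carbinol carbon), the nitrogen being protonated beforehand so that it cannot sequester the catalyst.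

**Step 12**
Reactants: 25 homoallylic alcohol
Product: 26 methyl 6-[(1R,2R)-1-(dimethoxymethoxy)-1-[8-methoxy-6-(methoxymethoxy)-3-methylisoquinolin-7-yl]but-3-en-2-yl]-4-(methoxymethoxy)-2-oxo-2H-pyran-3-carboxylate
Conditions: HC(OMe)3 (neat), pyridinium p-toluenesulfonate (0.5 equiv), 40 °C, reduced pressure; Et3N
Reagents that add atoms: trimethyl orthoformate COC(OC)OC
Why: acid-catalysed alkoxy exchange of an orthoformate with the secondary alcohol, driven by removal of methanol, should give the mixed orthoformate without touching either stereocentre, the isoquinoline buffering the medium against benzylic ionisation.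

**Step 13**
Reactants: 26 mixed orthoformate; 27 2-chloro-1,1-dimethoxyethane
Product: 30 methyl 6-[(1R,2R)-1-[(1,3-dimethoxyprop-2-yn-1-yl)oxy]-1-[8-methoxy-6-(methoxymethoxy)-3-methylisoquinolin-7-yl]but-3-en-2-yl]-4-(methoxymethoxy)-2-oxo-2H-pyran-3-carboxylate (both epimers at the acetal carbon), via lithium methoxyacetylide 28 (not isolated), via methoxyethynylzinc chloride 29 (not isolated)
Conditions: 27, LiNEt2 (3 equiv per 27), THF, −78 → 0 °C; ZnCl2, 0 °C; then 26, ZnCl2, CH2Cl2, −20 °C → rt; aqueous NaHCO3; Et3N-deactivated silica
Reagents that add atoms: none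
Why: double elimination of the chloroacetal gives the alkoxyacetylide, and after transmetalation ZnCl2 ionises one methoxy group of the orthoformate to a dialkoxycarbenium ion that the soft alkynylzinc captures (alkynylation of an orthoformate to a propargylic acetal) without attacking the pyrone, the new acetal carbon being formed without control.

**Step 14**
Reactants: 30 alkynyl mixed acetal
Product: 32 methyl (3R,4S)-4-ethenyl-1,8-dimethoxy-6-(methoxymethoxy)-3-[8-methoxy-6-(methoxymethoxy)-3-methylisoquinolin-7-yl]-3,4-dihydro-1H-isochromene-7-carboxylate (both C1 epimers), via bridged lactone cycloadduct 31 (not isolated)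
Conditions: toluene (0.005 M), 2,6-di-tert-butyl-4-methylphenol (cat.), 120 °C, sealed tube
Reagents that add atoms: none
Why: the methoxyalkyne adds across C6 and C3 of the tethered 2-pyrone in an intramolecular Diels–Alder reaction with inverse electron demand, and the bridged lactone 31 aromatises irreversibly by retro-Diels–Alder loss of CO2; the closest known reaction type is the thermal pyrone–alkyne cycloaddition/decarboxylation used for benzannulation. Ring B closes as a six-membered ring in the cycloaddition itself, because the four-atom tether (vinyl-bearing carbon, carbinol carbon, oxygen, acetal carbon) joins pyrone C6 to the alkyne carbon remote from the methoxy group; ring A closes through the new C6–alkyne and C3–C(OMe) bonds followed by CO2 extrusion. No stereocentre is created: the two existing carbon centres are untouched and the acetal carbon is epimeric before and after. The step needs regioselectivity, which the tether enforces and which the polarity of the partners supports (the nucleophilic alkyne carbon β to oxygen meets the electrophilic C6 of the ester-activated pyrone), and chemoselectivity for the alkyne over the vinyl group, which sits on the carbon next to C6 and cannot reach the diene. Because the ynol ether is a methyl ether, the retro-ene loss of an alkene that turns higher alkoxyalkynes into ketenes is not available on heating.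

**Step 15**
Reactants: 32 vinyl isochroman ester
Product: 33 methyl (3R,4R)-4-(1-hydroxyethyl)-1,8-dimethoxy-6-(methoxymethoxy)-3-[8-methoxy-6-(methoxymethoxy)-3-methylisoquinolin-7-yl]-3,4-dihydro-1H-isochromene-7-carboxylate (epimers at C1 and at the carbinol carbon)
Conditions: Co(acac)2 (20 mol%), PhSiH3, O2 (1 atm), THF/i-PrOH, rt
Reagents that add atoms: dioxygen O=O
Why: cobalt-catalysed hydrogen-atom-transfer hydration of the terminal alkene (Mukaiyama hydration) puts oxygen on the internal carbon with Markovnikov selectivity and without moving the double bond into conjugation with ring A, and the uncontrolled carbinol centre disappears in step 17.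

**Step 16**
Reactants: 33 hydroxy ester
Product: 34 1-[(3R,4R)-7-(hydroxymethyl)-1,8-dimethoxy-6-(methoxymethoxy)-3-[8-methoxy-6-(methoxymethoxy)-3-methylisoquinolin-7-yl]-3,4-dihydro-1H-isochromen-4-yl]ethanol (epimers at C1 and at the carbinol carbon)
Conditions: LiAlH4, THF, 0 °C → rt; H2O, aqueous NaOH
Reagents that add atoms: none
Why: hydride reduction of the hindered aryl ester gives the benzylic alcohol (any ketone carried over from step 15 converges to the same diol), while the acetals and, at this temperature, the isoquinoline are left alone.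

**Step 17**
Reactants: 34 diol
Product: 35 (3R,4S)-4-acetyl-1,8-dimethoxy-6-(methoxymethoxy)-3-[8-methoxy-6-(methoxymethoxy)-3-methylisoquinolin-7-yl]-3,4-dihydro-1H-isochromene-7-carbaldehyde (both C1 epimers)
Conditions: Dess–Martin periodinane (3 equiv), NaHCO3, CH2Cl2, 0 °C → rt
Reagents that add atoms: none
Why: Dess–Martin oxidation converts the benzylic alcohol into the aldehyde and the secondary alcohol into the methyl ketone under buffered conditions that should not epimerise the ketone α-carbon.

**Step 18**
Reactants: 35 keto aldehyde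
Product: 37 target CNP0584953.1, via diphenol methyl acetal 36 (not isolated)
Conditions: CF3CO2H/CH2Cl2/H2O (20:78:2), 0 °C → rt; aqueous NaHCO3
Reagents that add atoms: none
Why: acid removes both methoxymethyl ethers and ionises the cyclic methyl acetal to an oxocarbenium ion that the freed isoquinoline phenol captures intramolecularly (transacetalisation), closing ring C as a bridged acetal whose only possible configuration (R) is dictated by the neighbouring carbinol centre.

**Compound list**
1 | dimethyl malonate | COC(=O)CC(=O)OC | starting material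
2 | diketene (4-methylideneoxetan-2-one) | C=C1CC(=O)O1 | starting material
3 | sodium dimethyl malonate | COC(=O)[CH-]C(=O)OC.[Na+] | intermediate (not isolated)
4 | sodium enolate of dimethyl 2-(3-oxobutanoyl)malonate | COC(=O)C(C(=O)OC)=C([O-])CC(C)=O.[Na+] | intermediate (not isolated)
5 | methyl 4-hydroxy-6-methyl-2-oxo-2H-pyran-3-carboxylate | COC(=O)c1c(O)cc(C)oc1=O | intermediate
6 | methyl 4-(methoxymethoxy)-6-methyl-2-oxo-2H-pyran-3-carboxylate | COC(=O)c1c(OCOC)cc(C)oc1=O | intermediate
7 | lithium dienolate of 6, drawn as the 6-lithiomethyl form | [Li]Cc1cc(OCOC)c(C(=O)OC)c(=O)o1 | intermediate (not isolated)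
8 | lithium alkoxide of methyl 6-(2-hydroxypropyl)-4-(methoxymethoxy)-2-oxo-2H-pyran-3-carboxylate (racemic) | CC(O[Li])Cc1cc(OCOC)c(C(=O)OC)c(=O)o1 | intermediate (not isolated)
9 | methyl 4-(methoxymethoxy)-6-[2-(methylsulfonyloxy)propyl]-2-oxo-2H-pyran-3-carboxylate (racemic) | CC(OS(C)(=O)=O)Cc1cc(OCOC)c(C(=O)OC)c(=O)o1 | intermediate (not isolated)
10 | methyl 4-(methoxymethoxy)-2-oxo-6-[(E)-prop-1-enyl]-2H-pyran-3-carboxylate | C/C=C/c1cc(OCOC)c(C(=O)OC)c(=O)o1 | intermediate
11 | methyl 4-(methoxymethoxy)-2-oxo-6-[(E)-3-(4,4,5,5-tetramethyl-1,3,2-dioxaborolan-2-yl)prop-1-enyl]-2H-pyran-3-carboxylate | CC1(C)OB(C/C=C/c2cc(OCOC)c(C(=O)OC)c(=O)o2)OC1(C)C | intermediate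
12 | 2,4-dihydroxy-6-methylbenzaldehyde | Cc1cc(O)cc(O)c1C=O | starting material
13 | 2-hydroxy-4-(methoxymethoxy)-6-methylbenzaldehyde | Cc1cc(OCOC)cc(O)c1C=O | intermediate
14 | 2-methoxy-4-(methoxymethoxy)-6-methylbenzaldehyde | COc1cc(OCOC)cc(C)c1C=O | intermediate
15 | lithium [2-methoxy-4-(methoxymethoxy)-6-methylphenyl](4-methylpiperazin-1-yl)methanolate | COc1cc(OCOC)cc(C)c1C(O[Li])N1CCN(C)CC1 | intermediate (not isolated)
16 | 3-lithio derivative of 15 | COc1c([Li])c(OCOC)cc(C)c1C(O[Li])N1CCN(C)CC1 | intermediate (not isolated)
17 | 3-iodo-2-methoxy-4-(methoxymethoxy)-6-methylbenzaldehyde | COc1c(I)c(OCOC)cc(C)c1C=O | intermediate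
18 | (E)-N-tert-butyl-1-[3-iodo-2-methoxy-4-(methoxymethoxy)-6-methylphenyl]methanimine | COc1c(I)c(OCOC)cc(C)c1/C=N/C(C)(C)C | intermediate
19 | benzylic lithium derivative of 18 | [Li]Cc1cc(OCOC)c(I)c(OC)c1/C=N/C(C)(C)C | intermediate (not isolated)
20 | 1-[2-[(E)-(tert-butylimino)methyl]-4-iodo-3-methoxy-5-(methoxymethoxy)phenyl]propan-2-one | CC(=O)Cc1cc(OCOC)c(I)c(OC)c1/C=N/C(C)(C)C | intermediate (not isolated)
21 | 7-iodo-8-methoxy-6-(methoxymethoxy)-3-methylisoquinoline | Cc1cc2cc(OCOC)c(I)c(OC)c2cn1 | intermediate
22 | [8-methoxy-6-(methoxymethoxy)-3-methylisoquinolin-7-yl]magnesium chloride (LiCl complex) | Cc1cc2cc(OCOC)c([Mg]Cl)c(OC)c2cn1 | intermediate (not isolated)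
23 | 8-methoxy-6-(methoxymethoxy)-3-methylisoquinoline-7-carbaldehyde | Cc1cc2cc(OCOC)c(C=O)c(OC)c2cn1 | intermediate
24 | 7-formyl-8-methoxy-6-(methoxymethoxy)-3-methylisoquinolin-2-ium tetrafluoroborate | Cc1cc2cc(OCOC)c(C=O)c(OC)c2c[nH+]1.F[B-](F)(F)F | intermediate (not isolated)
25 | methyl 6-[(1R,2R)-1-hydroxy-1-[8-methoxy-6-(methoxymethoxy)-3-methylisoquinolin-7-yl]but-3-en-2-yl]-4-(methoxymethoxy)-2-oxo-2H-pyran-3-carboxylate | COc1c([C@H](O)[C@H](c2cc(OCOC)c(C(=O)OC)c(=O)o2)C=C)c(OCOC)cc2cc(C)ncc12 | intermediate
26 | methyl 6-[(1R,2R)-1-(dimethoxymethoxy)-1-[8-methoxy-6-(methoxymethoxy)-3-methylisoquinolin-7-yl]but-3-en-2-yl]-4-(methoxymethoxy)-2-oxo-2H-pyran-3-carboxylate | COc1c([C@H](OC(OC)OC)[C@H](c2cc(OCOC)c(C(=O)OC)c(=O)o2)C=C)c(OCOC)cc2cc(C)ncc12 | intermediate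
27 | 2-chloro-1,1-dimethoxyethane (chloroacetaldehyde dimethyl acetal) | COC(CCl)OC | starting material
28 | lithium methoxyacetylide | COC#C[Li] | intermediate (not isolated)
29 | (methoxyethynyl)zinc chloride | COC#C[Zn]Cl | intermediate (not isolated)
30 | methyl 6-[(1R,2R)-1-[(1,3-dimethoxyprop-2-yn-1-yl)oxy]-1-[8-methoxy-6-(methoxymethoxy)-3-methylisoquinolin-7-yl]but-3-en-2-yl]-4-(methoxymethoxy)-2-oxo-2H-pyran-3-carboxylate, both epimers at the acetal carbon | COc1c([C@H](OC(OC)C#COC)[C@H](c2cc(OCOC)c(C(=O)OC)c(=O)o2)C=C)c(OCOC)cc2cc(C)ncc12 | intermediate (key-step precursor)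
31 | bridged lactone cycloadduct (2-oxabicyclo[2.2.2]octa-5,7-dien-3-one fused to the new dihydropyran ring; alkyne carbons bonded to former pyrone C6 and C3) | COC1=C2C(OC)O[C@@H](c4c(OCOC)cc5cc(C)ncc5c4OC)[C@@H](C=C)C23C=C(OCOC)C1(C(=O)OC)C(=O)O3 | intermediate (not isolated)
32 | methyl (3R,4S)-4-ethenyl-1,8-dimethoxy-6-(methoxymethoxy)-3-[8-methoxy-6-(methoxymethoxy)-3-methylisoquinolin-7-yl]-3,4-dihydro-1H-isochromene-7-carboxylate, both C1 epimers | COc1c(C(=O)OC)c(OCOC)cc2c1C(OC)O[C@@H](c1c(OCOC)cc3cc(C)ncc3c1OC)[C@H]2C=C | intermediate (key-step product)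
33 | methyl (3R,4R)-4-(1-hydroxyethyl)-1,8-dimethoxy-6-(methoxymethoxy)-3-[8-methoxy-6-(methoxymethoxy)-3-methylisoquinolin-7-yl]-3,4-dihydro-1H-isochromene-7-carboxylate, epimers at C1 and at the carbinol carbon | COc1c(C(=O)OC)c(OCOC)cc2c1C(OC)O[C@@H](c1c(OCOC)cc3cc(C)ncc3c1OC)[C@H]2C(C)O | intermediate
34 | 1-[(3R,4R)-7-(hydroxymethyl)-1,8-dimethoxy-6-(methoxymethoxy)-3-[8-methoxy-6-(methoxymethoxy)-3-methylisoquinolin-7-yl]-3,4-dihydro-1H-isochromen-4-yl]ethanol, epimers at C1 and at the carbinol carbon | COc1c(CO)c(OCOC)cc2c1C(OC)O[C@@H](c1c(OCOC)cc3cc(C)ncc3c1OC)[C@H]2C(C)O | intermediate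
35 | (3R,4S)-4-acetyl-1,8-dimethoxy-6-(methoxymethoxy)-3-[8-methoxy-6-(methoxymethoxy)-3-methylisoquinolin-7-yl]-3,4-dihydro-1H-isochromene-7-carbaldehyde, both C1 epimers | COc1c(C=O)c(OCOC)cc2c1C(OC)O[C@@H](c1c(OCOC)cc3cc(C)ncc3c1OC)[C@H]2C(C)=O | intermediate
36 | (3R,4S)-4-acetyl-6-hydroxy-3-(6-hydroxy-8-methoxy-3-methylisoquinolin-7-yl)-1,8-dimethoxy-3,4-dihydro-1H-isochromene-7-carbaldehyde, both C1 epimers | COc1c(C=O)c(O)cc2c1C(OC)O[C@@H](c1c(O)cc3cc(C)ncc3c1OC)[C@H]2C(C)=O | intermediate (not isolated)
37 | CNP0584953.1: bridged acetal with ring A (methoxy, formyl, hydroxy), pyran ring B carrying the acetyl group, dioxin ring C and the 8-methoxy-3-methylisoquinoline; acetal carbon R, carbinol carbon R, acetyl-bearing carbon S | COc1c(C=O)c(O)cc2c1[C@H]1Oc3cc4cc(C)ncc4c(OC)c3[C@H](O1)[C@H]2C(C)=O | target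

**Totals**
Total step count: 18.
Longest linear sequence: 14 steps (steps 5–18, from 12).

**Steps most likely to fail**

Step 11. A residual free-base fraction of the isoquinoline may bind the phosphoric acid, or the isoquinolinium may itself promote an unselective background addition, so that enantioselectivity erodes. Addition to the doubly ortho-substituted aldehyde may also be slow. The fallback sets out from 10 and 23 and returns at 25. Wohl–Ziegler bromination of 10 (N-bromosuccinimide, azobis(isobutyronitrile), PhCF3, 80 °C) would give the allylic bromide F1. A catalytic asymmetric Nozaki–Hiyama allylation of 23 with F1 (CrCl2, Mn powder, Me3SiCl, a C2-symmetric tridentate bis(oxazolinyl)carbazole ligand, THF) adds through the γ-carbon of the allylchromium species with anti selectivity and is indifferent to the basic nitrogen. It would give the trimethylsilyl ether F2, which dilute aqueous HCl cleaves to 25.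

Step 13. Ionisation may expel the secondary alkoxy group and return 25, the very ionisable product may be alkynylated a second time, or the amine-laden reagent mixture may attack the pyrone. The fallback sets out from 25 and from reagent 29 and returns at 30. Reagent 29 is first combined with trimethyl orthoformate (ZnCl2, THF) away from the substrate to give 1,3,3-trimethoxyprop-1-yne F3, which can be distilled. Alcohol 25 is silylated (Me3SiCl, imidazole) to the silyl ether F2 and exchanged with F3 under Me3SiOTf catalysis with 2,6-di-tert-butylpyridine at −78 °C (silyl-triflate-mediated transacetalisation of a silyl ether). This forms 30 under aprotic conditions with the valuable substrate as the limiting component.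

Step 14. Thermal decomposition of the alkoxyalkyne acetal (ionisation at the acetal carbon, oligomerisation) may outrun a cycloaddition that the freely rotating tether slows down. The fallback sets out from 25 by way of its silyl ether F2 and returns at 32. The cycloaddition is run between two molecules: F2 is heated with an excess of the robust alkyne F3 (xylene, 140 °C), where polarity alone should direct the acetal-bearing alkyne carbon to C6 of the pyrone. Loss of CO2 would give the benzaldehyde dimethyl acetal F4. Pyridinium p-toluenesulfonate in methanol then removes the silyl group and closes ring B by transacetalisation to give 32.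

**Further compounds**
F1 | step 11 | methyl 6-[(E)-3-bromoprop-1-enyl]-4-(methoxymethoxy)-2-oxo-2H-pyran-3-carboxylate | BrC/C=C/c1cc(OCOC)c(C(=O)OC)c(=O)o1
F2 | step 11 | methyl 6-[(1R,2R)-1-[8-methoxy-6-(methoxymethoxy)-3-methylisoquinolin-7-yl]-1-(trimethylsilyloxy)but-3-en-2-yl]-4-(methoxymethoxy)-2-oxo-2H-pyran-3-carboxylate | COc1c([C@H](O[Si](C)(C)C)[C@H](c2cc(OCOC)c(C(=O)OC)c(=O)o2)C=C)c(OCOC)cc2cc(C)ncc12
F3 | step 13 | 1,3,3-trimethoxyprop-1-yne | COC#CC(OC)OC
F4 | step 14 | methyl 3-(dimethoxymethyl)-2-methoxy-6-(methoxymethoxy)-4-[(1R,2S)-1-[8-methoxy-6-(methoxymethoxy)-3-methylisoquinolin-7-yl]-1-(trimethylsilyloxy)but-3-en-2-yl]benzoate | COc1c(C(=O)OC)c(OCOC)cc([C@H](C=C)[C@@H](O[Si](C)(C)C)c2c(OCOC)cc3cc(C)ncc3c2OC)c1C(OC)OC
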